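**Retrosynthetic overview**

1. The C19 acid is made last by oxidising the C19 alcohol. The C3 acetate is what remains of a cyclic 3,19-orthoacetate. The C12–C13 bond comes from a C12 tosylate and the 2-butadienyl Grignard reagent.
2. C9–C11 and the C8(17) methylene are formed together by a Johnson–Claisen rearrangement of a Δ8(9)-17-ol. H-5 (cis to C19 and C20) comes from hydroxyl-directed hydrogenation of a Δ5 olefin.
3. Ring B is disconnected at C7–C8 and C9–C10: Diels–Alder reaction of the ring-A diene C7=C6–C5=C10 with methyl (E)-3-nitroacrylate (C8=C9), then loss of HNO2.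
4. Enabling feature: in ring B (C5 to C10) the C8(17) methylene and the C11-bearing C9 are vicinal. With H-5 removed they read as a cyclohexa-1,4-diene (C5=C6, C8=C9, C17 at the acid level) on the quaternary C10. That is the cycloadduct of a diene inscribed in ring A (C10 with its methyl as one terminus) and a two-carbon acetylene equivalent.
5. Ring A with C3 and C4 comes from (R)-carvone (two enolate alkylations, Criegee rearrangement). Ring order: A (chiral pool), then B (cycloaddition).

Key step: step 8

Remark: the SMILES is read as (1R,2R,4aR,5S,8aS), a cis-fused (5β-H) labdane with H-5, CH3-20, C19 and the C9 side chain on the β-face and 3-OAc and CH3-18 on the α-face; labdane numbering is used throughout, also for the monocyclic ring-A compounds (β = face of C19).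

**Route**

Step 1
Reactants: 1 (R)-(−)-carvone
Product: 3 (5R,6S)-6-methylcarvone, via lithium dienolate 2 (not isolated)
Conditions: LiN(i-Pr)2, THF, −78 °C; MeI, −78 → −20 °C
Reagents that add atoms: iodomethane, CI
Why: Kinetic α′-deprotonation gives the cross-conjugated dienolate, whose alkylation (enolate alkylation) should occur mainly anti to the isopropenyl group; this centre is planarised again in step 2, so either epimer is usable.

Step 2
Reactants: 3 (5R,6S)-6-methylcarvone
Product: 5 (5S,6R)-6-(hydroxymethyl)-6-methylcarvone, via lithium enolate 4 (not isolated)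
Conditions: LiN(i-Pr)2, THF, −78 °C; CH2O (gas, from cracked paraformaldehyde), −78 °C; aq. NH4Cl
Reagents that add atoms: formaldehyde, C=O
Why: Crossed aldol addition of the tetrasubstituted enolate to monomeric formaldehyde should take place on the face opposite to the neighbouring isopropenyl group, which sets the quaternary C4 with CH2OH (C19) trans and CH3 (C18) cis to the future C3 substituent.

Step 3
Reactants: 5 (5S,6R)-6-(hydroxymethyl)-6-methylcarvone
Product: 6 TBS ether of 5
Conditions: TBSCl, imidazole, DMAP (cat.), DMF, 0 °C → rt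
Reagents that add atoms: tert-butyldimethylsilyl chloride, C[Si](C)(Cl)C(C)(C)C
Why: Silylation of the neopentyl primary alcohol blocks retro-aldol loss of formaldehyde and provides the bulky C4 substituent that later steers the cycloaddition.

Step 4
Reactants: 6 TBS ether of 5
Product: 8 ring-A enone 3α-acetate, via methoxy hydroperoxide 7 (not isolated)
Conditions: O3, CH2Cl2/MeOH, NaHCO3, −78 °C; then Ac2O, Et3N, DMAP (cat.), 0 → 40 °C
Reagents that add atoms: ozone, [O-][O+]=O; methanol, CO
Why: Ozone should cleave the electron-rich isopropenyl group much faster than the conjugated enone, and acetylation of the α-methoxy hydroperoxide triggers the Criegee rearrangement, in which the ring carbon migrates to oxygen with retention, so C3 receives its acetoxy group (acetyl carbons = former isopropenyl C and CH3) with the configuration of carvone.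

Step 5
Reactants: 8 ring-A enone 3α-acetate
Product: 10 ring-A enol triflate, via lithium enolate 9 (not isolated)
Conditions: LiBH(s-Bu)3 (1.05 equiv), THF, −78 °C; then N-(5-chloro-2-pyridyl)bis(trifluoromethanesulfonimide), −78 → 0 °C
Reagents that add atoms: N-(5-chloropyridin-2-yl)-1,1,1-trifluoro-N-(trifluoromethylsulfonyl)methanesulfonamide, FC(F)(F)S(=O)(=O)N(c1ccc(Cl)cn1)S(=O)(=O)C(F)(F)F
Why: Conjugate reduction of the enone (1,2-attack is blocked by the adjacent quaternary C4) gives the regiodefined C5=C10 enolate, which is trapped as the enol triflate; the acetate should survive one equivalent of hydride at −78 °C.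

Step 6
Reactants: 10 ring-A enol triflate
Product: 11 ring-A diene
Conditions: CH2=CHSnBu3, Pd(PPh3)4 (5 mol %), LiCl, THF, 65 °C
Reagents that add atoms: tributyl(vinyl)stannane, C=C[Sn](CCCC)(CCCC)CCCC
Why: Stille coupling of a hindered cyclohexenyl triflate with a vinylstannane gives the 1-vinylcyclohexene diene C7=C6–C5=C10.

Step 7
Reactants: 12 methyl acrylate
Product: 14 methyl (E)-3-nitroacrylate, via iodo nitro ester 13 (not isolated)
Conditions: N2O4, I2, Et2O, 0 °C; then NaOAc, Et2O, 0 °C → rt
Reagents that add atoms: dinitrogen tetroxide, [O-][N+](=O)[N+](=O)[O-]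
Why: Nitro-iodination of the acrylate followed by base-induced loss of HI (E1cB) gives the doubly activated (E)-dienophile.

Step 8
Reactants: 11 ring-A diene + 14 methyl (E)-3-nitroacrylate
Product: 15 Diels–Alder adduct (Δ5-octalin nitro ester)
Conditions: toluene, BHT (cat.), 60 °C, dark
Reagents that add atoms: none
Why: Concerted, asynchronous normal-demand Diels–Alder reaction: the unsubstituted terminus C7 bonds first to the ester-bearing carbon of the dienophile (β to the nitro group, largest LUMO coefficient) and the nitro-bearing carbon then closes onto the fully substituted terminus C10, so ring B is closed by an intermolecular [4+2] closure with the future C17 carboxyl on C8 and the removable nitro group on C9. The closest known reaction type is the cycloaddition of 1-vinyl-2,6,6-trisubstituted cyclohexenes with acetylenic esters, combined with the use of a β-nitroacrylate as a propiolate equivalent of reversed regiochemistry. The quaternary centre C10 is set by π-facial selectivity: allylic 1,2-strain with the C5 vinyl group and the trans relation to the C3 acetate should place the large CH2OTBS group on C4 pseudoaxial on the β-face, so the dienophile adds to the α-face, syn to the C4 methyl, and C20 ends up cis to C19. C8 and C9 become trans (E-dienophile, nitro endo expected), but both centres are erased in step 11, so only regio- and facial selectivity matter. No Lewis acid is needed, which should keep the silyl ether, the acetate and the diene intact.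

Step 9
Reactants: 15 Diels–Alder adduct
Product: 16 adduct 19-alcohol
Conditions: HF·pyridine, THF, 0 °C → rt
Reagents that add atoms: none
Why: Fluoride-mediated desilylation frees the C19 hydroxyl needed as directing group, and the acidic medium avoids premature loss of HNO2.

Step 10
Reactants: 16 adduct 19-alcohol
Product: 17 cis-fused (5β-H) nitro ester
Conditions: H2 (1 atm), [Ir(cod)(PCy3)(py)]PF6 (10 mol %), CH2Cl2, 0 °C → rt
Reagents that add atoms: none
Why: Hydroxyl-directed homogeneous hydrogenation: the cationic iridium catalyst binds the C19 hydroxyl on the β-face and should deliver H2 to the hindered C5=C6 olefin from that face, giving the cis ring fusion (H-5 syn to C19 and C20) against the intrinsic steric bias.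

Step 11
Reactants: 17 cis-fused nitro ester
Product: 18 Δ8(9)-enoate (C17 ester)
Conditions: DBU, THF, 0 °C → rt
Reagents that add atoms: none
Why: E1cB elimination of nitrous acid (C8–H is α to the ester) gives the C8=C9 enoate with C9 unsubstituted, the regiochemistry opposite to that of a propiolate adduct.

Step 12
Reactants: 18 Δ8(9)-enoate
Product: 19 Δ8(9)-3α,17,19-triol
Conditions: i-Bu2AlH (6 equiv), CH2Cl2, −78 → 0 °C; aq. potassium sodium tartrate
Reagents that add atoms: none
Why: 1,2-Reduction of the enoate gives the allylic C17 alcohol, and the acetate is cleaved at the same time, which is intended.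

Step 13
Reactants: 19 Δ8(9)-3α,17,19-triol
Product: 21 C12 ethyl ester with 8(17)-methylene and cyclic 3,19-orthoacetate, via ketene acetal 20 (not isolated)
Conditions: MeC(OEt)3 (solvent), EtCO2H (cat.), 140 °C, EtOH distilled off
Reagents that add atoms: triethyl orthoacetate, CCOC(C)(OCC)OCC
Why: Johnson–Claisen rearrangement: the [3,3] shift of the ketene acetal forms C9–C11 and the C8(17) methylene, and the new bond should enter from the convex β-face because the α-face of C9 is shielded in both chair–chair conformers of the cis-decalin (by the axial C4 methyl or by axial C1); the same reagent ties the trans 3,19-diol as a cyclic orthoacetate (both epimers at the orthoester carbon are usable).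

Step 14
Reactants: 21 C12 ethyl ester
Product: 22 C12 alcohol
Conditions: LiAlH4, THF, 0 °C; NaOH work-up
Reagents that add atoms: none
Why: Hydride reduction of the ester gives the primary alcohol, while the orthoester, like an acetal, is inert to LiAlH4 and to the basic work-up.

Step 15
Reactants: 22 C12 alcohol
Product: 23 C12 tosylate
Conditions: TsCl, Et3N, DMAP (cat.), CH2Cl2, 0 °C
Reagents that add atoms: 4-toluenesulfonyl chloride, Cc1ccc(cc1)S(=O)(=O)Cl
Why: Sulfonylation of the only free hydroxyl group, a unhindered primary one.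

Step 16
Reactants: 23 C12 tosylate
Product: 24 triene 3,19-orthoacetate
Conditions: CH2=CH–C(MgCl)=CH2 (made in the flask from 2-chlorobuta-1,3-diene and Mg, THF), Li2CuCl4 (5 mol %), THF, −30 → 0 °C
Reagents that add atoms: buta-1,3-dien-2-ylmagnesium chloride, C=CC(=C)[Mg]Cl
Why: Copper-catalysed cross-coupling of a primary tosylate with the 2-butadienyl Grignard reagent forms C12–C13 and gives the 2-substituted buta-1,3-diene directly; the orthoester should not react at this temperature.

Step 17
Reactants: 24 triene 3,19-orthoacetate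
Product: 25 3α-acetoxy-5β-labda-8(17),13(16),14-trien-19-ol
Conditions: AcOH/THF/H2O (2:2:1), 0 °C → rt, short reaction time
Reagents that add atoms: water, O
Why: Mild acid hydrolysis of the cyclic orthoacetate goes through the dioxanylium ion and its hemiorthoester, which should collapse kinetically with release of the less hindered primary oxygen and leave the acetyl group on the secondary O3 (orthoester-mediated monoacylation of the more hindered hydroxyl of a diol).

Step 18
Reactants: 25 3α-acetoxy trien-19-ol
Product: 26 3α-acetoxy trien-19-al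
Conditions: Dess–Martin periodinane, NaHCO3, CH2Cl2, 0 °C → rt
Reagents that add atoms: none
Why: Dess–Martin oxidation of the neopentyl primary alcohol under buffered, non-basic conditions; the α-carbon is quaternary, so neither epimerisation nor β-elimination of acetate is possible, and 3→19 acyl migration is avoided by using 25 at once.

Step 19
Reactants: 26 3α-acetoxy trien-19-al
Product: 27 3α-acetoxy-5β-labda-8(17),13(16),14-trien-19-oic acid
Conditions: NaClO2, NaH2PO4, 2-methylbut-2-ene (excess), t-BuOH/H2O, 0 °C → rt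
Reagents that add atoms: sodium chlorite, [Na+].[O-]Cl=O
Why: Pinnick oxidation converts the hindered aldehyde into the acid, with 2-methylbut-2-ene scavenging HOCl so that the exocyclic methylene, the diene and the acetate should be untouched.

**Compound list**

1 | (R)-(−)-carvone, (5R)-2-methyl-5-(prop-1-en-2-yl)cyclohex-2-en-1-one | CC1=CC[C@@H](C(C)=C)CC1=O | starting material
2 | lithium dienolate of 1 (C6 deprotonated) | CC1=CC[C@@H](C(C)=C)C=C1[O-].[Li+] | intermediate (not isolated)
3 | (5R,6S)-2,6-dimethyl-5-(prop-1-en-2-yl)cyclohex-2-en-1-one (6-methyl trans to isopropenyl) | CC1=CC[C@@H](C(C)=C)[C@H](C)C1=O | intermediate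
4 | lithium enolate of 3 | CC1=CC[C@@H](C(C)=C)C(C)=C1[O-].[Li+] | intermediate (not isolated)
5 | (5S,6R)-6-(hydroxymethyl)-2,6-dimethyl-5-(prop-1-en-2-yl)cyclohex-2-en-1-one (CH2OH trans, CH3 cis to isopropenyl) | CC1=CC[C@@H](C(C)=C)[C@](C)(CO)C1=O | intermediate
6 | (5S,6R)-6-[(tert-butyldimethylsilyloxy)methyl]-2,6-dimethyl-5-(prop-1-en-2-yl)cyclohex-2-en-1-one | CC1=CC[C@@H](C(C)=C)[C@](C)(CO[Si](C)(C)C(C)(C)C)C1=O | intermediate
7 | 6-[(tert-butyldimethylsilyloxy)methyl]-5-(1-hydroperoxy-1-methoxyethyl)-2,6-dimethylcyclohex-2-en-1-one (mixture at the peroxy carbon) | CC1=CC[C@@H](C(C)(OC)OO)[C@](C)(CO[Si](C)(C)C(C)(C)C)C1=O | intermediate (not isolated)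
8 | (1R,2S)-2-[(tert-butyldimethylsilyloxy)methyl]-2,4-dimethyl-3-oxocyclohex-4-en-1-yl acetate (3α-OAc cis to 18-CH3, trans to 19-CH2OTBS) | CC1=CC[C@@H](OC(C)=O)[C@](C)(CO[Si](C)(C)C(C)(C)C)C1=O | intermediate
9 | lithium C5=C10 enolate from 1,4-reduction of 8 | CC1=C([O-])[C@@](C)(CO[Si](C)(C)C(C)(C)C)[C@H](OC(C)=O)CC1.[Li+] | intermediate (not isolated)
10 | (1R,2S)-2-[(tert-butyldimethylsilyloxy)methyl]-2,4-dimethyl-3-[(trifluoromethylsulfonyl)oxy]cyclohex-3-en-1-yl acetate | CC1=C(OS(=O)(=O)C(F)(F)F)[C@@](C)(CO[Si](C)(C)C(C)(C)C)[C@H](OC(C)=O)CC1 | intermediate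
11 | (1R,2S)-2-[(tert-butyldimethylsilyloxy)methyl]-3-ethenyl-2,4-dimethylcyclohex-3-en-1-yl acetate (ring-A diene) | CC1=C(C=C)[C@@](C)(CO[Si](C)(C)C(C)(C)C)[C@H](OC(C)=O)CC1 | intermediate
12 | methyl acrylate | C=CC(=O)OC | starting material
13 | methyl 2-iodo-3-nitropropanoate (racemic) | COC(=O)C(I)C[N+](=O)[O-] | intermediate (not isolated)
14 | methyl (E)-3-nitroprop-2-enoate | COC(=O)/C=C/[N+](=O)[O-] | intermediate
15 | methyl 3α-acetoxy-19-(tert-butyldimethylsilyloxy)-9α-nitro-11,12,13,14,15,16-hexanorlabd-5-en-17-oate (8α-H, 10β-CH3, 4α-CH3) | [O-][N+](=O)[C@@H]1[C@@H](C(=O)OC)CC=C2[C@]1(C)CC[C@@H](OC(C)=O)[C@]2(C)CO[Si](C)(C)C(C)(C)C | intermediate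
16 | methyl 3α-acetoxy-19-hydroxy-9α-nitro-11,12,13,14,15,16-hexanorlabd-5-en-17-oate | [O-][N+](=O)[C@@H]1[C@@H](C(=O)OC)CC=C2[C@]1(C)CC[C@@H](OC(C)=O)[C@]2(C)CO | intermediate
17 | methyl 3α-acetoxy-19-hydroxy-9α-nitro-11,12,13,14,15,16-hexanor-5β-labdan-17-oate (cis-fused) | [O-][N+](=O)[C@@H]1[C@@H](C(=O)OC)CC[C@H]2[C@]1(C)CC[C@@H](OC(C)=O)[C@]2(C)CO | intermediate
18 | methyl 3α-acetoxy-19-hydroxy-11,12,13,14,15,16-hexanor-5β-labd-8-en-17-oate | C1=C(C(=O)OC)CC[C@H]2[C@]1(C)CC[C@@H](OC(C)=O)[C@]2(C)CO | intermediate
19 | 11,12,13,14,15,16-hexanor-5β-labd-8-ene-3α,17,19-triol | C1=C(CO)CC[C@H]2[C@]1(C)CC[C@@H](O)[C@]2(C)CO | intermediate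
20 | 17-O-(1-ethoxyethenyl) ketene acetal of 19 with 3α,19-O-(1-ethoxyethylidene) bridge | C1=C(COC(=C)OCC)CC[C@H]2[C@]1(C)CC[C@H]1OC(C)(OCC)OC[C@]21C | intermediate (not isolated)
21 | ethyl 3α,19-(1-ethoxyethylidenedioxy)-13,14,15,16-tetranor-5β-labd-8(17)-en-12-oate (9β side chain; epimers at the orthoester carbon) | CCOC(=O)C[C@H]1C(=C)CC[C@H]2[C@]1(C)CC[C@H]1OC(C)(OCC)OC[C@]21C | intermediate
22 | 3α,19-(1-ethoxyethylidenedioxy)-13,14,15,16-tetranor-5β-labd-8(17)-en-12-ol | OCC[C@H]1C(=C)CC[C@H]2[C@]1(C)CC[C@H]1OC(C)(OCC)OC[C@]21C | intermediate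
23 | 12-O-(4-toluenesulfonyl) derivative of 22 | Cc1ccc(cc1)S(=O)(=O)OCC[C@H]1C(=C)CC[C@H]2[C@]1(C)CC[C@H]1OC(C)(OCC)OC[C@]21C | intermediate
24 | 3α,19-(1-ethoxyethylidenedioxy)-5β-labda-8(17),13(16),14-triene | C=CC(=C)CC[C@H]1C(=C)CC[C@H]2[C@]1(C)CC[C@H]1OC(C)(OCC)OC[C@]21C | intermediate
25 | 3α-acetoxy-5β-labda-8(17),13(16),14-trien-19-ol | C=CC(=C)CC[C@H]1C(=C)CC[C@H]2[C@]1(C)CC[C@@H](OC(C)=O)[C@]2(C)CO | intermediate
26 | 3α-acetoxy-5β-labda-8(17),13(16),14-trien-19-al | C=CC(=C)CC[C@H]1C(=C)CC[C@H]2[C@]1(C)CC[C@@H](OC(C)=O)[C@]2(C)C=O | intermediate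
27 | 3α-acetoxy-5β-labda-8(17),13(16),14-trien-19-oic acid, (1R,2R,4aR,5S,8aS) | C=CC(=C)CC[C@H]1C(=C)CC[C@H]2[C@]1(C)CC[C@@H](OC(C)=O)[C@]2(C)C(=O)O | target

**Step count and risks**

Total step count: 19. Longest linear sequence: 18 steps (steps 1–6 and 8–19, from carvone).

Steps most likely to fail:

1. Step 8 (cycloaddition). The dienophile may add to the β-face through the alternative half-chair of ring A (C4 methyl pseudoaxial), giving the C10 epimer, or the adduct may lose HNO2 on heating.

2. Step 10 (directed hydrogenation). Hydrogen may be delivered from the α-face, or the trisubstituted olefin between two quaternary carbons may not turn over. The fallback sets out from 16 and returns at 17; it uses a hydroxyl-directed intramolecular ionic hydrogenation. Silylation with t-Bu2SiHCl and imidazole gives the di-tert-butylsilyl ether F1. CF3CO2H in CH2Cl2 at −20 °C protonates C6, and the tethered Si–H should deliver hydride to the C5 cation on the β-face, giving the silyl trifluoroacetate F2. HF·pyridine then frees 17.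

3. Step 17 (orthoacetate opening). The opening may be unselective, or the acetyl group may migrate from O3 to O19. The fallback sets out from 24 and returns at target 27; it abandons the orthoester as acetate source. Hydrolysis (AcOH/H2O) and then K2CO3/MeOH on the crude mixture of 25 and the 19-acetate isomer F3 gives the 3α,19-diol F4. TEMPO/PhI(OAc)2 oxidises only the primary alcohol to the 3α-hydroxy aldehyde F5, Pinnick oxidation gives the 3α-hydroxy acid F6, and acetylation (Ac2O, pyridine, DMAP, aqueous work-up) gives 27.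

Further compounds
F1 | step 10 | 19-O-(di-tert-butylsilyl) ether of 16 | [O-][N+](=O)[C@@H]1[C@@H](C(=O)OC)CC=C2[C@]1(C)CC[C@@H](OC(C)=O)[C@]2(C)CO[SiH](C(C)(C)C)C(C)(C)C
F2 | step 10 | 19-O-[di-tert-butyl(trifluoroacetoxy)silyl] ether of 17 | [O-][N+](=O)[C@@H]1[C@@H](C(=O)OC)CC[C@H]2[C@]1(C)CC[C@@H](OC(C)=O)[C@]2(C)CO[Si](OC(=O)C(F)(F)F)(C(C)(C)C)C(C)(C)C
F3 | step 17 | 19-acetoxy-5β-labda-8(17),13(16),14-trien-3α-ol | C=CC(=C)CC[C@H]1C(=C)CC[C@H]2[C@]1(C)CC[C@@H](O)[C@]2(C)COC(C)=O
F4 | step 17 | 5β-labda-8(17),13(16),14-triene-3α,19-diol | C=CC(=C)CC[C@H]1C(=C)CC[C@H]2[C@]1(C)CC[C@@H](O)[C@]2(C)CO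
F5 | step 17 | 3α-hydroxy-5β-labda-8(17),13(16),14-trien-19-al | C=CC(=C)CC[C@H]1C(=C)CC[C@H]2[C@]1(C)CC[C@@H](O)[C@]2(C)C=O
F6 | step 17 | 3α-hydroxy-5β-labda-8(17),13(16),14-trien-19-oic acid | C=CC(=C)CC[C@H]1C(=C)CC[C@H]2[C@]1(C)CC[C@@H](O)[C@]2(C)C(=O)O
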